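**Plan**

- Numbering used throughout: dienone ring C1 (C=O), C2 (allyl), C3 (H), C4 (quaternary; OMe and arylpropenyl), C5 (OMe), C6 (H).
- Enabling feature: the vinylogous methyl ester O=C1–C6H=C5–OMe of the cyclohexa-2,5-dienone ring. C5, next to the quaternary C4, has the oxidation level and the methoxy group of a methyl ester, so the ring bond C5=C6 is cut to a C5 methyl ester and a phosphorus ylide at C6 (ring-closing Wittig olefination of an ester). The enol ether can then form in one position only.
- Further cuts: C1–C6 (acylation of Ph3P=CH2), C2–allyl (Stille coupling), C1–C2 (acylation of an acetylide), C3–C4 (alkynylation of an α-keto ester), side-chain C=C (aldol condensation).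
- Forward: one chain is joined linearly from veratraldehyde and 2-oxobutanoic acid, the cis C2=C3 bond is set by syn-hydrostannation of an ynoate, and the only ring is closed in the last step.
- Stereochemistry: C4 comes from a catalyst-controlled enantioselective alkynylation of the keto ester and no later step breaks a bond to it; the E side-chain alkene comes from the condensation.

Key step: step 9

Assumption: the facial sense of the amino-alcohol/Zn(OTf)2-catalysed alkynylation on this keto ester is not known in advance. The route is written for the ligand antipode that delivers the alkyne to the Re face of the ketone. Either antipode is obtained in two steps (N,N-dimethylation, O-silylation) from the commercial 2-amino-1-(4-nitrophenyl)propane-1,3-diol.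

**Route**

Step 1
Reactants: 1 3,4-dimethoxybenzaldehyde; 2 2-oxobutanoic acid
Product: 3 (3E)-4-(3,4-dimethoxyphenyl)-3-methyl-2-oxobut-3-enoic acid
Conditions: KOH (2.5 equiv), MeOH–H2O, 0 °C to rt; then aq. HCl
Reagents that add atoms: none
Why: Claisen–Schmidt crossed aldol condensation: the keto acid can enolise only at its CH2, the aldehyde has no α-hydrogen, and E1cB dehydration should give the more stable E enone with the aryl group trans to the acyl group.

Step 2
Reactants: 3
Product: 4 methyl (3E)-4-(3,4-dimethoxyphenyl)-3-methyl-2-oxobut-3-enoate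
Conditions: MeI, KHCO3, DMF, rt
Reagents that add atoms: iodomethane, CI
Why: SN2 O-methylation of the carboxylate formed with KHCO3 gives the ester without acid, which could add methanol to the enone or ketalise the 2-oxo group.

Step 3
Reactants: 4; 5 ethynyltrimethylsilane
Product: 6 methyl (2R,3E)-4-(3,4-dimethoxyphenyl)-2-hydroxy-3-methyl-2-[(trimethylsilyl)ethynyl]but-3-enoate
Conditions: Zn(OTf)2 (20 mol %), threo-3-(tert-butyldimethylsilyloxy)-2-(dimethylamino)-1-(4-nitrophenyl)propan-1-ol (22 mol %, the enantiomer that gives the 2R alcohol), Et3N (30 mol %), toluene, 70 °C, sealed vessel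
Reagents that add atoms: none
Why: The alkyne, metalated in situ by Zn(OTf)2/Et3N, adds 1,2 to the ketone of the two-point-bound α-keto ester inside the chiral amino-alkoxide complex of Zn(OTf)2 (catalytic enantioselective alkynylation of α-keto esters); attack on the Re face sets C4 and gives the 2R alcohol, and 1,4-addition is not expected because the β-carbon is shielded by the α-methyl group and the aryl ring.

Step 4
Reactants: 6
Product: 8 methyl (2S,3E)-4-(3,4-dimethoxyphenyl)-2-ethynyl-2-methoxy-3-methylbut-3-enoate, via silylalkyne methyl ether 7 (not isolated)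
Conditions: NaH, MeI, THF–DMF, 0 °C; then MeOH, K2CO3 (cat.), rt
Reagents that add atoms: iodomethane, CI
Why: Williamson etherification of the tertiary alkoxide (made more acidic by the α-ester) is followed by base-catalysed methanolysis of the C(sp)–Si bond; C4 has no hydrogen and no bond to it is broken, so the configuration holds and only the descriptor changes from R to S because ethynyl ranks below the alkenyl group.

Step 5
Reactants: 8
Product: 9 5-methyl 1-phenyl (4R)-4-[(1E)-1-(3,4-dimethoxyphenyl)prop-1-en-2-yl]-4-methoxypent-2-ynedioate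
Conditions: LiN(SiMe3)2, THF, −78 °C; then ClCO2Ph, −78 °C
Reagents that add atoms: phenyl chloroformate, O=C(Cl)Oc1ccccc1
Why: LiN(SiMe3)2 deprotonates only the terminal alkyne and the acetylide is C-acylated by the chloroformate (alkynoate synthesis); the phenyl ester is chosen so that C1 can later be told apart from the hindered C5 methyl ester.

Step 6
Reactants: 9
Product: 10 5-methyl 1-phenyl (2E,4S)-4-[(1E)-1-(3,4-dimethoxyphenyl)prop-1-en-2-yl]-4-methoxy-2-(tributylstannyl)pent-2-enedioate
Conditions: Bu3SnH, Pd(PPh3)4 (3 mol %), THF, 0 °C to rt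
Reagents that add atoms: tributyltin hydride, CCCC[SnH](CCCC)CCCC
Why: Hydrostannation catalysed by zerovalent palladium adds H and SnBu3 syn across the ynoate, with tin going to the carbon α to the ester and away from the quaternary C4, so that the C1 carboxyl and C4 end up cis on C2=C3 (the same reaction type gives α-stannyl butenolides from γ-hydroxy ynoates).

Step 7
Reactants: 10; 11 3-bromoprop-1-ene (allyl bromide)
Product: 12 5-methyl 1-phenyl (2Z,4S)-4-[(1E)-1-(3,4-dimethoxyphenyl)prop-1-en-2-yl]-4-methoxy-2-(prop-2-en-1-yl)pent-2-enedioate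
Conditions: Pd2(dba)3 (2.5 mol %), AsPh3 (20 mol %), CuI (10 mol %), DMF, 40 °C
Reagents that add atoms: none
Why: Stille cross-coupling of the alkenylstannane with the allyl electrophile (copper-assisted transmetalation) proceeds with retention of alkene geometry, so the allyl group takes the place of tin on C2 and C1 stays cis to C4.

Step 8
Reactants: 12
Product: 13 methyl (2S,3Z)-2-[(1E)-1-(3,4-dimethoxyphenyl)prop-1-en-2-yl]-2-methoxy-5-oxo-4-(prop-2-en-1-yl)-6-(triphenyl-λ5-phosphanylidene)hex-3-enoate
Conditions: Ph3PCH3Br (2.2 equiv), KN(SiMe3)2 (2.1 equiv), THF, 0 °C; then 12, −78 to 0 °C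
Reagents that add atoms: methylenetriphenylphosphorane, C=P(c1ccccc1)(c1ccccc1)c1ccccc1 (made in the flask from Ph3PCH3Br and KN(SiMe3)2)
Why: C-Acylation of the non-stabilised ylide by the aryl ester, followed by deprotonation of the acylphosphonium salt by the second equivalent of ylide (transylidation), gives the stabilised acyl ylide; the phenyl ester should react in preference to the methyl ester because phenoxide is the far better leaving group and the methyl ester sits on the neopentyl-like quaternary C4.

Step 9
Reactants: 13
Product: 14 (4S)-4-[(1E)-1-(3,4-dimethoxyphenyl)prop-1-en-2-yl]-4,5-dimethoxy-2-(prop-2-en-1-yl)cyclohexa-2,5-dien-1-one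
Conditions: toluene (0.02 M), 110 °C, argon
Reagents that add atoms: none
Why: On heating, the ylide carbon C6 adds to the carbonyl carbon of the C5 methyl ester, the betaine closes to a 1,2-oxaphosphetane, and cycloreversion expels Ph3P=O, leaving the C5=C6 double bond with the ester methoxy still on C5, so the vinylogous methyl ester arises directly and in only one possible regiochemistry. The closest known reaction type is the non-classical intramolecular Wittig olefination of ester carbonyls by stabilised ylides, as used to close tetronates from ester-tethered acyl ylides and 3-alkoxycycloalkenones from alkoxycarbonyl keto ylides. The six-membered carbocycle (C1 to C6) closes in a 6-(enolendo)-exo-trig mode, the enolate-type C1=C6 bond of the ylide lying inside the new ring and the ester C=O outside it. No stereocentre is formed: C4 bears no hydrogen and none of its bonds is broken, so its S configuration is carried through, and the C2=C3 bond is already cis. The step needs olefination to win over acyl substitution with loss of methoxide and over intermolecular reaction; the cis C2=C3 bond set in step 6 holds C6 within bonding distance of C5, the α-methoxy group raises the electrophilicity of the ester, and the strong P=O bond together with the non-polar solvent should favour collapse of the oxaphosphetane over ionisation to methoxide.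

**Compound list**

1 | 3,4-dimethoxybenzaldehyde | COc1ccc(C=O)cc1OC | starting material
2 | 2-oxobutanoic acid | CCC(=O)C(=O)O | starting material
3 | (3E)-4-(3,4-dimethoxyphenyl)-3-methyl-2-oxobut-3-enoic acid | OC(=O)C(=O)/C(C)=C/c1ccc(OC)c(OC)c1 | intermediate
4 | methyl (3E)-4-(3,4-dimethoxyphenyl)-3-methyl-2-oxobut-3-enoate | COC(=O)C(=O)/C(C)=C/c1ccc(OC)c(OC)c1 | intermediate
5 | ethynyltrimethylsilane | C#C[Si](C)(C)C | starting material
6 | methyl (2R,3E)-4-(3,4-dimethoxyphenyl)-2-hydroxy-3-methyl-2-[(trimethylsilyl)ethynyl]but-3-enoate | COC(=O)[C@](O)(C#C[Si](C)(C)C)/C(C)=C/c1ccc(OC)c(OC)c1 | intermediate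
7 | methyl (2R,3E)-4-(3,4-dimethoxyphenyl)-2-methoxy-3-methyl-2-[(trimethylsilyl)ethynyl]but-3-enoate | COC(=O)[C@](OC)(C#C[Si](C)(C)C)/C(C)=C/c1ccc(OC)c(OC)c1 | intermediate
8 | methyl (2S,3E)-4-(3,4-dimethoxyphenyl)-2-ethynyl-2-methoxy-3-methylbut-3-enoate | COC(=O)[C@](OC)(C#C)/C(C)=C/c1ccc(OC)c(OC)c1 | intermediate
9 | 5-methyl 1-phenyl (4R)-4-[(1E)-1-(3,4-dimethoxyphenyl)prop-1-en-2-yl]-4-methoxypent-2-ynedioate | COC(=O)[C@](OC)(C#CC(=O)Oc1ccccc1)/C(C)=C/c1ccc(OC)c(OC)c1 | intermediate
10 | 5-methyl 1-phenyl (2E,4S)-4-[(1E)-1-(3,4-dimethoxyphenyl)prop-1-en-2-yl]-4-methoxy-2-(tributylstannyl)pent-2-enedioate | COC(=O)[C@](OC)(/C=C(/[Sn](CCCC)(CCCC)CCCC)C(=O)Oc1ccccc1)/C(C)=C/c1ccc(OC)c(OC)c1 | intermediate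
11 | 3-bromoprop-1-ene (allyl bromide) | C=CCBr | starting material
12 | 5-methyl 1-phenyl (2Z,4S)-4-[(1E)-1-(3,4-dimethoxyphenyl)prop-1-en-2-yl]-4-methoxy-2-(prop-2-en-1-yl)pent-2-enedioate | COC(=O)[C@](OC)(/C=C(/CC=C)C(=O)Oc1ccccc1)/C(C)=C/c1ccc(OC)c(OC)c1 | intermediate
13 | methyl (2S,3Z)-2-[(1E)-1-(3,4-dimethoxyphenyl)prop-1-en-2-yl]-2-methoxy-5-oxo-4-(prop-2-en-1-yl)-6-(triphenyl-λ5-phosphanylidene)hex-3-enoate | COC(=O)[C@](OC)(/C=C(/CC=C)C(=O)C=P(c1ccccc1)(c1ccccc1)c1ccccc1)/C(C)=C/c1ccc(OC)c(OC)c1 | intermediate
14 | (4S)-4-[(1E)-1-(3,4-dimethoxyphenyl)prop-1-en-2-yl]-4,5-dimethoxy-2-(prop-2-en-1-yl)cyclohexa-2,5-dien-1-one | C=CCC1=C[C@](OC)(/C(C)=C/c2ccc(OC)c(OC)c2)C(OC)=CC1=O | target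

**Summary**

Total step count: 9. Longest linear sequence: 9 steps (from 1 and 2 to 14).

Steps most likely to fail:

1. Step 9. The betaine may collapse by loss of methoxide (acyl substitution giving a cyclic diacyl ylide) instead of by loss of Ph3P=O, or the hindered ester may not be reached before the ylide decomposes thermally. The fallback sets out from 13 and comes back at 14; it makes the C5–C6 bond by enolate acylation and sets the enol ether afterwards. The C–P bond of 13 is cleaved reductively with Zn dust in AcOH at rt to give the methyl ketone F1. F1 is cyclised with LiN(SiMe3)2 in THF (−78 to 0 °C, Dieckmann-type condensation onto the C5 methyl ester) to the cyclic 1,3-dione F2. F2 is O-methylated with Me3SiCHN2 in toluene–MeOH at 0 °C to give 14. Methylation at the other oxygen would give a regioisomeric enol ether, which would have to be removed by chromatography; this loss is the price of the fallback.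

2. Step 8. The non-stabilised ylide may attack the C5 methyl ester as well, or the acylation at the hindered C1 carbonyl may stall. The fallback sets out from 12 and comes back at 13; it differentiates the two carboxyl groups by hydrolysis and acylates the ylide at a temperature at which no ester reacts. The phenyl ester of 12 is hydrolysed selectively with LiOH (1 equiv) in THF–H2O at 0 °C to the carboxylic acid F3. F3 is converted under neutral conditions with 1-chloro-N,N,2-trimethylprop-1-en-1-amine in CH2Cl2 at 0 °C into the acid chloride F4. F4 is added to Ph3P=CH2 (2 equiv) in THF at −78 °C to give 13.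

3. Step 3. Facial selectivity in the alkyne addition may be poor, because the conjugated, α-branched keto ester may bind to the catalyst differently from simple aryl or alkyl keto esters. The fallback sets out from 4 and comes back at 6; it replaces asymmetric catalysis by resolution. LiC≡CSiMe3 (from 5 and n-BuLi) is added to 4 in THF at −78 °C to give the racemic propargylic alcohol F5. The enantiomers of F5 are separated by preparative chromatography on a chiral stationary phase, and the 2R enantiomer is 6.

**Further compounds**

F1 | step 9 | methyl (2S,3Z)-2-[(1E)-1-(3,4-dimethoxyphenyl)prop-1-en-2-yl]-2-methoxy-5-oxo-4-(prop-2-en-1-yl)hex-3-enoate | COC(=O)[C@](OC)(/C=C(/CC=C)C(C)=O)/C(C)=C/c1ccc(OC)c(OC)c1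
F2 | step 9 | (4S)-4-[(1E)-1-(3,4-dimethoxyphenyl)prop-1-en-2-yl]-4-methoxy-6-(prop-2-en-1-yl)cyclohex-5-ene-1,3-dione | C=CCC1=C[C@](OC)(/C(C)=C/c2ccc(OC)c(OC)c2)C(=O)CC1=O
F3 | step 8 | (2Z,4S)-4-[(1E)-1-(3,4-dimethoxyphenyl)prop-1-en-2-yl]-4,5-dimethoxy-5-oxo-2-(prop-2-en-1-yl)pent-2-enoic acid | COC(=O)[C@](OC)(/C=C(/CC=C)C(=O)O)/C(C)=C/c1ccc(OC)c(OC)c1
F4 | step 8 | methyl (2S,3Z)-4-(chlorocarbonyl)-2-[(1E)-1-(3,4-dimethoxyphenyl)prop-1-en-2-yl]-2-methoxyhepta-3,6-dienoate | COC(=O)[C@](OC)(/C=C(/CC=C)C(=O)Cl)/C(C)=C/c1ccc(OC)c(OC)c1
F5 | step 3 | methyl (3E)-4-(3,4-dimethoxyphenyl)-2-hydroxy-3-methyl-2-[(trimethylsilyl)ethynyl]but-3-enoate (racemate) | COC(=O)C(O)(C#C[Si](C)(C)C)/C(C)=C/c1ccc(OC)c(OC)c1
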